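Late in a run the curves slow down. From 40.0 h to 50.0 h the summer run gains 4.6 percentage points and the autumn run 4.7 points. So I ask how many chains share the monomer at the end.

| setting | autumn | summer | Wednesday's | Monday's |
|---|---|---|---|---|
| free monomer | 0.020 M | 0.020 M | 0.020 M | 0.020 M |
| transfer agent | 0.60 mM | 0.30 mM | 0.600 mM | 0.600 mM |
| pre-initiator | 1 mol% | 1 mol% | 1 mol% | 2 mol% |
| impurity | 130 µM | 85 µM | 85 µM | 85 µM |
| remark | run made earlier | run made earlier |  |  |
| time |  |  | 10 d | 10 d |

| run | time / h | monomer in chains / % |
|---|---|---|
| autumn | 3.00 | 1.4 |
| autumn | 10.0 | 9.5 |
| autumn | 15.0 | 22.2 |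
| autumn | 25.0 | 44.6 |
| autumn | 40.0 | 61.6 |
| autumn | 50.0 | 66.3 |
| summer | 3.00 | 1.3 |
| summer | 10.0 | 21.8 |
| summer | 15.0 | 42.4 |
| summer | 25.0 | 70.3 |
| summer | 40.0 | 87.7 |
| summer | 50.0 | 92.3 |

(scatter of a reading: 0.5 percentage points)

1. which of the two ends with the longer chains by the average number of monomer units in a chain (chains begun, living or dead) ("neither" if they lie within 10%) (Wednesday's / Monday's / neither)
2. average number of monomer units in a chain (chains begun, living or dead) at the end, Wednesday's
3. average number of monomer units in a chain (chains begun, living or dead) at the end, Monday's

- the average divides the monomer in chains by the number of chains begun, living and dead together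
- the numbers in the tables scatter with a standard deviation of 0.5 percentage points
- the earlier runs do not show the number of chains; that part of a forecast is a guess
- no earlier run changes the charge of pre-initiator; that part of a forecast is a guess

I keep a ledger of the pre-initiator, mole by mole. Wednesday's flask is charged with 200 µM. The first entry assumes that impurity cancels it one for one, which takes 85 µM. The balance, 115 µM, goes to chains, one each. I call this the surviving charge: pre-initiator charged minus impurity charged. No run shows the chain count, so this entry is a guess. For Monday's flask the balance is 315 µM, and no run tests a change of pre-initiator.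

The readings give some support. The surviving charge of the summer run is 115 µM and that of the autumn run 70.0 µM, a ratio of 1.64. The first-order slopes from 15.0 h to 25.0 h read 0.0662 h⁻¹ and 0.0340 h⁻¹, a ratio of 1.95. The direction agrees, though the transfer agent differs too.

My zero is the even case, in which surviving chains share the monomer equally. Full conversion then gives 174 for Wednesday's and 63.5 for Monday's. The autumn run had less surviving charge and the same transfer agent as Wednesday's, and it reached 66.3%. At that conversion my estimate for Wednesday's is 115, which is longer than my full-conversion estimate of 63.5 for Monday's. I commit to Wednesday's.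

The forecast also says Wednesday's, with 145 against 60, from “Chains begun, guessed at about one per surviving centre”.

The flask gives Wednesday's: 160 for Wednesday's and 66.7 for Monday's.

    free monomer + initiator → living end + monomer in chains (k = 0.720 M⁻¹ min⁻¹)
    free monomer + living end → monomer in chains + living end, rate k2*[living end]*[free monomer] (k = 13.0 M⁻¹ min⁻¹)
    pre-initiator → initiator (k = 0.00320 min⁻¹)
    living end + transfer agent → dead chain (kL = 1.10 M⁻¹ min⁻¹)
    initiator + impurity → spent initiator (k = 1700 M⁻¹ min⁻¹)

In Wednesday's flask at 10.0 d, the ledger shows spent initiator 8.50 × 10⁻⁵ M and chains begun 115 µM, dead and living together. With 92.0% of the monomer in chains, the surviving charge gives 160. Wednesday's length moves by 16.0 at 68.4 µM or 99.2 µM of impurity, so a run there would test the forecast. A neighbour of Wednesday's flask carries 5.1 × 10⁻⁵ M of impurity, so its surviving charge is 149 µM. With 96.6% in chains, the reckoning gives 130, and that flask gives 130.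

All runs were generated by integration with made-up constants, and the scatter is random.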